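If an electrophile has two takers that run equally fast, product and quenched substrate come out one to one, so I took that even split as the zero of my scale.

common to all: protonated nucleophile 0.0216 M

| charge | electrophile | free base | protic impurity | remark | time |
|---|---|---|---|---|---|
| birch | 0.0060 M | 6 mM | 6 mM | run made earlier |  |
| alder | 0.0090 M | 6 mM | 6 mM | run made earlier |  |
| ash | 0.012 M | 9 mM | 6 mM | run made earlier |  |
| flask | 0.012 M | 6.00 mM | 6.00 mM |  | 6.0 d |

| run | time / d | electrophile / % | product / % |
|---|---|---|---|
| birch | 1.04 | 18.5 | 31.6 |
| birch | 2.08 | 9.4 | 41.8 |
| birch | 3.00 | 5.1 | 46.7 |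
| birch | 4.00 | 2.4 | 49.8 |
| birch | 5.00 | 1.4 | 51.4 |
| alder | 0.417 | 35.7 | 19.0 |
| alder | 0.833 | 24.8 | 24.9 |
| alder | 1.25 | 19.5 | 29.6 |
| alder | 2.50 | 11.0 | 38.6 |
| alder | 5.00 | 4.2 | 46.1 |
| ash | 0.417 | 37.7 | 16.9 |
| ash | 0.833 | 26.5 | 23.8 |
| ash | 1.25 | 22.3 | 28.6 |
| ash | 2.50 | 13.2 | 38.7 |
| ash | 5.00 | 5.9 | 47.3 |

(standard deviation of a reading: 0.3 percentage points)

- part of the electrophile that has reacted at 6.0 d
- share of the unused nucleophile that is free and not bound as protonated nucleophile, at 6.0 d

- what may be going on: acid set free + free base <-> salt of the base; electrophile + protic impurity -> quenched substrate; nucleophile + acid set free <-> protonated nucleophile; electrophile + nucleophile -> acid set free + product; electrophile <-> dormant form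
- what has gone from electrophile into another species counts as reacted, even if it can come back
- the earlier runs do not show how much of nucleophile is bound; that part of a forecast is a guess

The runs showed a ladder of times. Fastest: by 0.417 d, ash had lost 62.3 % of its electrophile, yet product stood at 16.9 %; the gap of 45.4 % held quench and dormant form. Next: birch's electrophile halved every 1.06 d between its first and last readings. Slower: ash, late on, took 2.15 d. Slowest: between 0.833 d and 5.00 d the ash gap drifted from 49.7 % to 46.8 % while product rose from 23.8 % to 47.3 %, and product over gap climbed from 0.479 to 1.01. I took that last figure as the split s, the amount of product over the amount in the gap, a ratio of amounts and not of rates. The flask has ash's electrophile and alder's base, and alder read 0.928, so I expected s near the even point. The readings did not show how nucleophile was bound, so any figure for the free share of the unused nucleophile was a guess.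

The forecast gave 91 % (86 % to 95 %) and 6 % (1 % to 25 %): “Released acid is eating the base and so the free nucleophile.”

    acid set free + free base ⇌ salt of the base (K = 1.40 × 10⁷ L mol⁻¹, k = 9.90 L mol⁻¹ h⁻¹)
    electrophile + protic impurity → quenched substrate (k = 6.60 L mol⁻¹ h⁻¹)
    nucleophile + acid set free ⇌ protonated nucleophile, settled at all times (K = 36000 L mol⁻¹)
    electrophile + nucleophile → acid set free + product (k = 100 L mol⁻¹ h⁻¹)
    electrophile ⇌ dormant form (K = 0.790, k = 0.0890 h⁻¹)

The flask gave 93.3 % and 0.578 %, with product at 44.4 %, quenched substrate at 43.2 % and dormant form at 5.69 %, so product over gap stood at 0.908 against my 1.01, while the rate of the product step over the quench was 1.9 just after the start and 1.8 at 6.00 d, the quench reaching the midpoint of its turnover at 0.590 d and the product step later, at 0.849 d. In the neighbour flask charged with 0.0036 M of protic impurity, my split scaled by the impurity charges gave 1.68, and product over gap in that flask stood at 1.31.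

The earlier runs and the new flask were generated by integration for substances that don't exist, and the scatter is random.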